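(Readings and results were computed on assumed constants; the scatter is artificial.)

3 ratios are asked of this flask, and I keep one ledger of where each mole of Z goes.

- amber: Z 0.0050 M; E 5.5 mM; the very flask that is asked about, followed so far
- flask: Z 0.0050 M; E 5.50 mM; time 1.0 h

amber run (percent of the Z charged)

| time / min | X / % | J / % |
|---|---|---|
| 4.00 | 49 | 40 |
| 8.00 | 49 | 45 |
| 12.0 | 47 | 52 |
| 15.0 | 48 | 51 |
| 20.0 | 46 | 53 |
| 25.0 | 48 | 55 |

(readings scatter by 1.5 percentage points)

1. ratio of X to J at 5.0 s
2. ratio of X to J at 2.5 min
3. ratio of X to J at 1.0 h

- given per volume of solution although it is solid: E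
- steps that have been proposed: Z -> L; Z + G -> Q; Q -> X; G + L -> J; Z <-> D; E <-> G
- at the start none of E is in solution

By the proposed steps, Z leaves either with G through Q to X, or through L, which later takes G to become J, while D returns to Z. So each mole of Z booked as X or J has cost one mole of G by either road. I therefore carry the cover, the charged cE divided by the charged cZ, here 1.10. It stands above one, so if E dissolves in the end, Z is the limiting reagent, X plus J must reach the whole charge, and cG should end at 0.500 mM.

Now I freeze what holds still. The 6 X readings of the amber run average 47.8 %, a reading with its scatter, while J climbs from 40 % to 55 %. At 4.00 min of that run, 11.0 % is still unbooked, which I read as L waiting for G. With X frozen, J closes at 52.2 %, so I commit to 0.917 for this flask at 1.0 h. The ledger has no clock, so I give no figure of my own for the earlier times.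

The forecast gives 8 at 5.0 s, 1.35 at 2.5 min and 0.91 at 1.0 h, the last just below mine, and it calls the first “probably well above 1, but this is very uncertain”.

The flask gives 20.6, 1.47 and 0.904, so the first lies above the forecast by a factor of 2.58, and the other two fall within the margin.

    Z → L (k = 0.0270 /s)
    Z + G → Q (k = 14.0 /M/s)
    Q → X (k = 0.710 /s)
    G + L → J (k = 4.00 /M/s)
    Z ⇌ D (K = 0.970, k = 0.330 /s)
    E ⇌ G, rate k6*(cs6 - [G]) while solid is left; crystals form when [G] > cs6 (solubility = 3.20 mM, k = 0.0690 /s)

At 1.00 h this flask holds cG at 5.00 × 10⁻⁴ M, the excess that its cover of 1.10 leaves over the charge of Z. In the neighbouring flask, E is cut to 0.0033 M, which lowers the cover from 1.10 to 0.660. The same reckoning now books 66.0 % of Z as X plus J and leaves 34.0 % unpaid as L. At 1.00 h, that neighbouring flask holds 38.7 % X and 27.3 % J, together 66.0 %, with 34.0 % L and cG at 2.16 × 10⁻¹⁴ M. Its ratio of X to J at 1.0 h stands at 1.42.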